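We would put the further 6.0 min of the gamma flask into fresh enzyme (autumn). One quantity carries that choice: how long the enzyme kept up with the dissolving solid.

| setting | gamma | eta | flask |
|---|---|---|---|
| solid substrate | 0.020 M | 0.020 M | 0.020 M |
| second substrate | 0.012 M | 0.012 M | 0.0120 M |
| free enzyme | 20 µM | 40 µM | 20 µM |
| temperature | 5 °C | −10 °C | 5 °C |
| remark | the very flask that is asked about, followed so far | run made earlier |  |
| time |  |  | 6.0 min |

| run | time / min | product / % | solid substrate / % |
|---|---|---|---|
| gamma | 1.50 | 20.2 | 79.2 |
| gamma | 3.00 | 30.7 | 63.7 |
| gamma | 5.00 | 32.6 | 59.6 |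
| gamma | 6.00 | 32.8 | 59.2 |
| eta | 0.333 | 4.9 | 95.0 |
| eta | 0.417 | 5.8 | 93.8 |
| eta | 1.00 | 14.7 | 85.5 |
| eta | 3.00 | 41.5 | 57.3 |

(each reading ± 0.3 percentage points)

- product, in percent of the solid substrate first charged, at 6.0 min
- the remedy with the largest gain of product, or "none" below 2 percentage points (autumn / noon / spring / dusk / dawn / none)
- product present, with what was taken out counted in, in percent of the solid substrate first charged, after noon
- product present, with what was taken out counted in, in percent of the solid substrate first charged, after spring

- autumn: at 6.0 min add free enzyme, 50.0% of the amount charged, then wait 6.0 min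
- noon: change nothing and wait 6.0 min more
- spring: at 6.0 min add second substrate, 100% of the amount charged, then wait 6.0 min
- dusk: at 6.0 min raise the temperature by 25 K, then wait 6.0 min
- dawn: at 6.0 min take out 90% of the product then present, then wait 6.0 min

- given per volume of solution although it is solid: solid substrate
- product that was removed still counts
- at the start none of the solid substrate is in solution
- additions bring no volume worth counting

The eta run makes product at 0.147 min⁻¹ of the charge up to 1.00 min. The gamma run, with half the enzyme and warmer, reads 0.135 min⁻¹ over its first 1.50 min. Since so different a flask gives so close a slope, we read it as the feed: solid substrate entering solution.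

On the fastest rung stands uptake. At 3.00 min the eta readings leave 1.20% of the charge dissolved, which is about 0.0816 min of feed. That is far shorter than the 3.00 min the eta run had been going, so up to that reading dissolution is the rate-limiting step in the eta run.

The next rung joins the two ends of the gamma run. The start gives the feed, the end gives the plateau, and their quotient is the working time, the last gamma product reading divided by the feed 2.23 min. The gamma readings still show solid, 59.2% at 6.00 min, so the stop is not for want of solid.

After the working time, the gamma solution fills up to 8.00% of the charge while product rises 0.2 percentage points in the last interval, within the scatter. Second substrate is not short: at one per product, 45.3% of it remains, and the eta run went further on the same charge. So we take the enzyme to have stopped. We reckon about 32.8% now, and a gain below the margin of 2 points from noon, spring, dusk or dawn. We expect autumn to draw on the dissolved stock, which by these readings exceeds the margin.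

The forecast gives 32.8%, autumn, 33% after noon and 33.1% after spring: “Fresh enzyme should therefore give the largest gain”. The flask gives 32.6%, and autumn gains 14 points, with 32.7% after noon and 32.7% after spring.

    free enzyme → unfolded enzyme (k = 0.00400 s⁻¹, Ea = 238 kJ mol⁻¹)
    starting material + free enzyme ⇌ starting complex (K = 250 M⁻¹, k = 3.50 × 10⁵ M⁻¹ s⁻¹, Ea = 23.0 kJ mol⁻¹, ΔH = −19.0 kJ mol⁻¹)
    second substrate + starting complex ⇌ ternary complex (K = 1000 M⁻¹, k = 30000 M⁻¹ s⁻¹, Ea = 13.0 kJ mol⁻¹, ΔH = −29.0 kJ mol⁻¹)
    ternary complex → free enzyme + product (k = 1300 s⁻¹, Ea = 56.0 kJ mol⁻¹)
    free enzyme + product → spent catalyst (k = 5.90 M⁻¹ s⁻¹, Ea = 36.0 kJ mol⁻¹)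
    solid substrate ⇌ starting material, rate k6*(cs6 - [starting material]) while solid is left; crystals form when [starting material] > cs6 (solubility = 1.70 mM, k = 0.0290 s⁻¹)
    (constants at 5 °C)

In the gamma flask, solid substrate dissolved at about 0.142 min⁻¹ up to 1.45 min, close to the feed, while free enzyme fell from 72.0% at 0.600 min to 1.14% at 3.00 min, with product then at 31.0%. In the neighbour charged with 8.0 × 10⁻⁶ M of free enzyme, product reached 28.5%, which reckoned with the same feed is a working time of 1.94 min, against 2.23 min for the gamma flask.

Readings and results are calculated for an exercise, and the scatter is random.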